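## Retrosynthetic overview

1. Feature: ring B (C1'–C6') is a 2-substituted resorcinol. C1' carries the ketone carbon and sits between the oxygen-bearing C2' and C6'; the methyl on C4' is para to C1' and bromine is on C5'. A vinylketene and an oxygenated alkyne give this pattern directly.
2. Endgame: the ring A aldehyde and the diaryl ketone come from a 1,4-diol by double Swern oxidation, with all phenols as MOM ethers removed last. The C–Br bond is made by NBS on the phenol released by the annulation (ring B becomes symmetric once desilylated).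
3. Key disconnection: ring B → siloxyalkyne 16 (carbinol carbon already bonded to ring A C6) + 3-methylcyclobut-2-enone 22. This forms C1'–C2' and C5'–C6' and closes the ring at C2'–C3'.
4. Siloxyalkyne 16 ← terminal alkyne 13 (acetylide oxidation) ← lactol 9 + ethynylmagnesium bromide ← 7-prenylphthalide 8 ← 3,5-dimethoxybenzoic acid. Enone 22 ← ethoxyacetylene + ketene, then MeLi.
5. Ring order: ring A is bought in; its fused lactone ring is temporary (made in step 1, opened in step 7). Ring B is the only ring built, in step 12.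

Key step: step 12

Remark: the target has no stereocentre. The lactol and carbinol centres carried through steps 6–16 are racemic and are removed by oxidation, so stereoisomer mixtures there are of no consequence.

## Route

Step 1
Reactants: 1 3,5-dimethoxybenzoic acid
Product: 3 4,6-dimethoxyisobenzofuran-1(3H)-one, via 2-(hydroxymethyl)-3,5-dimethoxybenzoic acid 2 (not isolated)
Conditions: 37% aq. CH2O, conc. HCl, AcOH, 90 °C
Reagents that add atoms: formaldehyde, C=O
Why: Blanc-type electrophilic hydroxymethylation should occur ortho to the carboxyl at the position ortho and para to the two methoxy groups, and the benzylic alcohol lactonises under the acid to the phthalide.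

Step 2
Reactants: 3 4,6-dimethoxyisobenzofuran-1(3H)-one
Product: 4 7-bromo-4,6-dimethoxyisobenzofuran-1(3H)-one
Conditions: NBS, MeCN, rt
Reagents that add atoms: N-bromosuccinimide, O=C1CCC(=O)N1Br
Why: Electrophilic aromatic bromination should go to C7, which is para to the C4 methoxy and ortho to the C6 methoxy, in preference to the hindered C5 between the two methoxy groups.

Step 3
Reactants: 4 7-bromo-4,6-dimethoxyisobenzofuran-1(3H)-one
Product: 5 7-bromo-4,6-dihydroxyisobenzofuran-1(3H)-one
Conditions: BBr3, CH2Cl2, −78 °C → rt; then H2O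
Reagents that add atoms: none
Why: Lewis-acid cleavage of aryl methyl ethers is tolerated by the lactone and the aryl bromide, and is done here before the acid-sensitive prenyl group is present.

Step 4
Reactants: 5 7-bromo-4,6-dihydroxyisobenzofuran-1(3H)-one
Product: 6 7-bromo-4,6-bis(methoxymethoxy)isobenzofuran-1(3H)-one
Conditions: MOMCl, i-Pr2NEt, DMF, 0 °C → rt
Reagents that add atoms: chloromethyl methyl ether, COCCl
Why: O-alkylation of both phenols gives acetal ethers that survive the reductive, organometallic, thermal and fluoride steps and are removed by mild acid at the end.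

Step 5
Reactants: 6 7-bromo-4,6-bis(methoxymethoxy)isobenzofuran-1(3H)-one; 7 tributyl(3-methylbut-2-en-1-yl)stannane
Product: 8 4,6-bis(methoxymethoxy)-7-(3-methylbut-2-en-1-yl)isobenzofuran-1(3H)-one
Conditions: Pd(PPh3)4 (10 mol %), LiCl, DMF, 90 °C
Reagents that add atoms: none
Why: Stille coupling of the aryl bromide, activated for oxidative addition by the ortho lactone carbonyl, should give the linear prenyl arene because reductive elimination from the allylpalladium intermediate takes place at the unsubstituted allyl terminus.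

Step 6
Reactants: 8 4,6-bis(methoxymethoxy)-7-(3-methylbut-2-en-1-yl)isobenzofuran-1(3H)-one
Product: 9 rac-4,6-bis(methoxymethoxy)-7-(3-methylbut-2-en-1-yl)-1,3-dihydroisobenzofuran-1-ol
Conditions: i-Bu2AlH (1.1 equiv), CH2Cl2, −78 °C; aq. potassium sodium tartrate
Reagents that add atoms: none
Why: Partial hydride reduction of the lactone stops at the lactol because the tetrahedral aluminium lactolate is stable at −78 °C; the new centre is racemic and is lost later.

Step 7
Reactants: 9 rac-lactol; 10 ethynylmagnesium bromide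
Product: 12 rac-1-[2-(hydroxymethyl)-3,5-bis(methoxymethoxy)-6-(3-methylbut-2-en-1-yl)phenyl]prop-2-yn-1-ol, via ring-opened aldehyde alkoxide 11 (not isolated)
Conditions: 10 (3.5 equiv), THF, 0 °C → rt; aq. NH4Cl
Reagents that add atoms: none
Why: One equivalent of the Grignard reagent deprotonates the lactol, whose ring-opened aldehyde form then undergoes Grignard 1,2-addition of the small acetylide; the carbinol centre forms without control (racemic) and is later oxidised to the ketone.

Step 8
Reactants: 12 rac-diol
Product: 13 rac-bis(tert-butyldimethylsilyl) ether of diol 12 (terminal alkyne)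
Conditions: TBSOTf (2.5 equiv), 2,6-lutidine, CH2Cl2, −78 → 0 °C
Reagents that add atoms: tert-butyldimethylsilyl trifluoromethanesulfonate, CC(C)(C)[Si](C)(C)OS(=O)(=O)C(F)(F)F
Why: The silyl triflate silylates both the primary benzylic and the hindered secondary propargylic hydroxyl, so that no free hydroxyl can capture the ketene intermediates of step 12.

Step 9
Reactants: 13 rac-bis-silyl ether alkyne
Product: 16 rac-tert-butyl({2-[1-(tert-butyldimethylsilyloxy)-3-(triisopropylsilyloxy)prop-2-yn-1-yl]-4,6-bis(methoxymethoxy)-3-(3-methylbut-2-en-1-yl)benzyl}oxy)dimethylsilane, via lithium acetylide 14 (not isolated), via lithium ynolate 15 (not isolated)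
Conditions: n-BuLi, THF, −78 °C; LiOOt-Bu (from t-BuOOH and LiN(SiMe3)2, THF, −78 °C), −78 → 0 °C; TIPSOTf, −78 → 0 °C
Reagents that add atoms: tert-butyl hydroperoxide, CC(C)(C)OO; triisopropylsilyl trifluoromethanesulfonate, CC(C)[Si](OS(=O)(=O)C(F)(F)F)(C(C)C)C(C)C
Why: Oxidation of a lithium acetylide by lithium tert-butyl peroxide gives the lithium ynolate, and the bulky silyl triflate traps it on oxygen to give the 1-siloxyalkyne.

Step 10
Reactants: 17 ethoxyacetylene; 18 acetyl chloride
Product: 20 3-ethoxycyclobut-2-en-1-one, via ketene 19 (not isolated)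
Conditions: Et3N, Et2O, 0 °C → rt
Reagents that add atoms: none
Why: Dehydrochlorination of the acid chloride gives ketene, which undergoes [2+2] cycloaddition with the electron-rich alkoxyalkyne, its carbonyl carbon bonding to the oxygen-remote alkyne carbon.

Step 11
Reactants: 20 3-ethoxycyclobut-2-en-1-one
Product: 22 3-methylcyclobut-2-en-1-one, via lithium alkoxide 21 (not isolated)
Conditions: MeLi, Et2O, −78 °C; then 1 M aq. HCl, 0 °C
Reagents that add atoms: methyllithium, C[Li]; water, O
Why: Stork–Danheiser sequence: 1,2-addition to the vinylogous ester followed by acid hydrolysis with allylic transposition gives the 3-methyl enone.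

Step 12
Reactants: 16 ring A siloxyalkyne; 22 3-methylcyclobut-2-en-1-one
Product: 27 rac-2-[(tert-butyldimethylsilyloxy){2-[(tert-butyldimethylsilyloxy)methyl]-3,5-bis(methoxymethoxy)-6-(3-methylbut-2-en-1-yl)phenyl}methyl]-5-methyl-3-(triisopropylsilyloxy)phenol, via vinylketene 23 (not isolated), via 4-vinylcyclobutenone 24 (not isolated), via dienylketene 25 (not isolated), via cyclohexadienone 26 (not isolated)
Conditions: 22 (1.5 equiv, two portions), toluene, 80 °C then 110 °C, sealed tube
Reagents that add atoms: none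
Why: Danheiser benzannulation: thermal four-electron electrocyclic opening of 22 gives vinylketene 23, whose carbonyl carbon adds in a [2+2] cycloaddition to the oxygen-remote, nucleophilic carbon of 16 while its α-carbon bonds to the siloxy carbon, giving 24 and forming C1'–C2' and C5'–C6'. A second four-electron opening gives dienylketene 25, which closes ring B at C2'–C3' by a thermal disrotatory six-electron electrocyclisation, and dienone 26 tautomerises to phenol 27. The closest known reaction type is the benzannulation of cyclobutenones with trialkylsiloxyalkynes to give resorcinol monosilyl ethers. No stereocentre is formed in the product; the racemic carbinol centre is untouched. The selectivity needed is the orientation of the ketene–alkyne cycloaddition, which the polarisation of the ynol ether fixes, so that the ring A carbinol carbon ends on C1' between the two oxygens with the methyl para to it. Ring B is grown around a carbon already bonded to ring A, so no bond has to be made to a doubly ortho-substituted arene carbon; the silyl ether on the carbinol keeps the ketenes from being trapped.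

Step 13
Reactants: 27 rac-resorcinol monosilyl ether
Product: 28 rac-6-bromo-2-[(tert-butyldimethylsilyloxy)(ring A aryl)methyl]-5-methyl-3-(triisopropylsilyloxy)phenol (ring A aryl as in 27)
Conditions: NBS (1.0 equiv), i-Pr2NH (10 mol %), CH2Cl2, −78 → 0 °C
Reagents that add atoms: N-bromosuccinimide, O=C1CCC(=O)N1Br
Why: Amine-catalysed ortho-bromination of a free phenol is much faster than attack on the ring A bis-acetal arene or the prenyl alkene; bromination para to the hydroxyl instead would converge on the same compound 29 in step 14.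

Step 14
Reactants: 28 rac-bromophenol silyl ether
Product: 29 rac-4-bromo-2-[(tert-butyldimethylsilyloxy)(ring A aryl)methyl]-5-methylbenzene-1,3-diol
Conditions: TBAF (1.05 equiv), THF, −40 °C; aq. NH4Cl
Reagents that add atoms: none
Why: Fluoride cleaves the aryl silyl ether, which has a phenoxide leaving group, far faster than the two alkyl tert-butyldimethylsilyl ethers at low temperature.

Step 15
Reactants: 29 rac-bromoresorcinol
Product: 30 rac-bis(methoxymethyl) ether of 29 (ring B 3-bromo-2,6-bis(methoxymethoxy)-4-methylphenyl; both tert-butyldimethylsilyl ethers retained)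
Conditions: NaH, MOMCl, DMF, 0 °C → rt
Reagents that add atoms: chloromethyl methyl ether, COCCl
Why: O-alkylation of both phenoxides by the small chloromethyl ether puts all four phenols under the same acetal protection, so that the oxidation is run without free phenols.

Step 16
Reactants: 30 rac-bis-silyl ether
Product: 31 rac-[3-bromo-2,6-bis(methoxymethoxy)-4-methylphenyl][2-(hydroxymethyl)-3,5-bis(methoxymethoxy)-6-(3-methylbut-2-en-1-yl)phenyl]methanol
Conditions: TBAF (5 equiv), THF, rt → 45 °C; aq. NH4Cl
Reagents that add atoms: none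
Why: Fluoride desilylation under basic conditions frees both alcohols without the acid that would ionise the ring B stabilised benzhydryl position.

Step 17
Reactants: 31 rac-diol
Product: 33 2-[3-bromo-2,6-bis(methoxymethoxy)-4-methylbenzoyl]-4,6-bis(methoxymethoxy)-3-(3-methylbut-2-en-1-yl)benzaldehyde, via bis(alkoxysulfonium) salt 32 (not isolated)
Conditions: (COCl)2 (4 equiv), DMSO (8 equiv), CH2Cl2, −78 °C; then Et3N (12 equiv), −78 → 0 °C
Reagents that add atoms: none
Why: In the Swern oxidation both hydroxyls are converted to alkoxysulfonium ions before base is added, so both carbonyls appear together and the mono-oxidised lactol, which would be over-oxidised to a lactone, is not formed.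

Step 18
Reactants: 33 tetrakis(methoxymethyl) keto aldehyde
Product: 34 Pestalone C, 2-(3-bromo-2,6-dihydroxy-4-methylbenzoyl)-4,6-dihydroxy-3-(3-methylbut-2-en-1-yl)benzaldehyde
Conditions: 6 M aq. HCl, THF, 40 °C
Reagents that add atoms: none
Why: Acid hydrolysis of the four aryl acetals, three of them assisted by an ortho carbonyl, is mild enough to leave the prenyl alkene, the aldehyde and the aryl bromide untouched.

## Compound list

1 | 3,5-dimethoxybenzoic acid | COc1cc(OC)cc(C(=O)O)c1 | starting material
2 | 2-(hydroxymethyl)-3,5-dimethoxybenzoic acid (not isolated) | COc1cc(OC)c(CO)c(c1)C(=O)O | intermediate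
3 | 4,6-dimethoxyisobenzofuran-1(3H)-one | COc1cc(OC)c2c(c1)C(=O)OC2 | intermediate
4 | 7-bromo-4,6-dimethoxyisobenzofuran-1(3H)-one | COc1cc(OC)c2c(c1Br)C(=O)OC2 | intermediate
5 | 7-bromo-4,6-dihydroxyisobenzofuran-1(3H)-one | Oc1cc(O)c2c(c1Br)C(=O)OC2 | intermediate
6 | 7-bromo-4,6-bis(methoxymethoxy)isobenzofuran-1(3H)-one | COCOc1cc(OCOC)c2c(c1Br)C(=O)OC2 | intermediate
7 | tributyl(3-methylbut-2-en-1-yl)stannane | CCCC[Sn](CCCC)(CCCC)CC=C(C)C | starting material
8 | 4,6-bis(methoxymethoxy)-7-(3-methylbut-2-en-1-yl)isobenzofuran-1(3H)-one | CC(C)=CCc1c(OCOC)cc(OCOC)c2c1C(=O)OC2 | intermediate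
9 | rac-4,6-bis(methoxymethoxy)-7-(3-methylbut-2-en-1-yl)-1,3-dihydroisobenzofuran-1-ol | CC(C)=CCc1c(OCOC)cc(OCOC)c2c1C(O)OC2 | intermediate
10 | ethynylmagnesium bromide | C#C[Mg]Br | starting material
11 | bromomagnesium [2-formyl-4,6-bis(methoxymethoxy)-3-(3-methylbut-2-en-1-yl)phenyl]methanolate (not isolated) | CC(C)=CCc1c(OCOC)cc(OCOC)c(CO[Mg]Br)c1C=O | intermediate
12 | rac-1-[2-(hydroxymethyl)-3,5-bis(methoxymethoxy)-6-(3-methylbut-2-en-1-yl)phenyl]prop-2-yn-1-ol | CC(C)=CCc1c(OCOC)cc(OCOC)c(CO)c1C(O)C#C | intermediate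
13 | rac-bis(tert-butyldimethylsilyl) ether of 12 | CC(C)=CCc1c(OCOC)cc(OCOC)c(CO[Si](C)(C)C(C)(C)C)c1C(O[Si](C)(C)C(C)(C)C)C#C | intermediate
14 | lithium acetylide of 13 (not isolated) | CC(C)=CCc1c(OCOC)cc(OCOC)c(CO[Si](C)(C)C(C)(C)C)c1C(O[Si](C)(C)C(C)(C)C)C#C[Li] | intermediate
15 | lithium ynolate from 14 (not isolated) | CC(C)=CCc1c(OCOC)cc(OCOC)c(CO[Si](C)(C)C(C)(C)C)c1C(O[Si](C)(C)C(C)(C)C)C#CO[Li] | intermediate
16 | rac-ring A propargylic siloxyalkyne (carbinol and hydroxymethyl as tert-butyldimethylsilyl ethers, alkyne oxygen as triisopropylsilyl ether) | CC(C)=CCc1c(OCOC)cc(OCOC)c(CO[Si](C)(C)C(C)(C)C)c1C(O[Si](C)(C)C(C)(C)C)C#CO[Si](C(C)C)(C(C)C)C(C)C | intermediate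
17 | ethoxyacetylene | CCOC#C | starting material
18 | acetyl chloride | CC(=O)Cl | starting material
19 | ketene (not isolated) | C=C=O | intermediate
20 | 3-ethoxycyclobut-2-en-1-one | CCOC1=CC(=O)C1 | intermediate
21 | lithium 3-ethoxy-1-methylcyclobut-2-en-1-olate (not isolated) | CCOC1=CC(C)(O[Li])C1 | intermediate
22 | 3-methylcyclobut-2-en-1-one | CC1=CC(=O)C1 | intermediate
23 | 3-methylbuta-1,3-dien-1-one, the vinylketene (not isolated) | C=C(C)C=C=O | intermediate
24 | 2-[ring A (silyloxy)methyl]-4-(prop-1-en-2-yl)-3-(triisopropylsilyloxy)cyclobut-2-en-1-one, stereoisomer mixture (not isolated) | CC(C)=CCc1c(OCOC)cc(OCOC)c(CO[Si](C)(C)C(C)(C)C)c1C(O[Si](C)(C)C(C)(C)C)C1=C(O[Si](C(C)C)(C(C)C)C(C)C)C(C(C)=C)C1=O | intermediate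
25 | dienylketene from ring opening of 24 (not isolated) | CC(C)=CCc1c(OCOC)cc(OCOC)c(CO[Si](C)(C)C(C)(C)C)c1C(O[Si](C)(C)C(C)(C)C)C(=C=O)C(O[Si](C(C)C)(C(C)C)C(C)C)=CC(C)=C | intermediate
26 | 2-[ring A (silyloxy)methyl]-5-methyl-3-(triisopropylsilyloxy)cyclohexa-2,4-dien-1-one (not isolated) | CC(C)=CCc1c(OCOC)cc(OCOC)c(CO[Si](C)(C)C(C)(C)C)c1C(O[Si](C)(C)C(C)(C)C)C1=C(O[Si](C(C)C)(C(C)C)C(C)C)C=C(C)CC1=O | intermediate
27 | rac-diarylmethanol silyl ether with ring B as 2-hydroxy-4-methyl-6-(triisopropylsilyloxy)phenyl | CC(C)=CCc1c(OCOC)cc(OCOC)c(CO[Si](C)(C)C(C)(C)C)c1C(O[Si](C)(C)C(C)(C)C)c1c(O)cc(C)cc1O[Si](C(C)C)(C(C)C)C(C)C | intermediate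
28 | rac-bromophenol, ring B as 3-bromo-2-hydroxy-4-methyl-6-(triisopropylsilyloxy)phenyl | CC(C)=CCc1c(OCOC)cc(OCOC)c(CO[Si](C)(C)C(C)(C)C)c1C(O[Si](C)(C)C(C)(C)C)c1c(O)c(Br)c(C)cc1O[Si](C(C)C)(C(C)C)C(C)C | intermediate
29 | rac-bromoresorcinol, ring B as 3-bromo-2,6-dihydroxy-4-methylphenyl | CC(C)=CCc1c(OCOC)cc(OCOC)c(CO[Si](C)(C)C(C)(C)C)c1C(O[Si](C)(C)C(C)(C)C)c1c(O)c(Br)c(C)cc1O | intermediate
30 | rac-bis-silyl ether, ring B as 3-bromo-2,6-bis(methoxymethoxy)-4-methylphenyl | CC(C)=CCc1c(OCOC)cc(OCOC)c(CO[Si](C)(C)C(C)(C)C)c1C(O[Si](C)(C)C(C)(C)C)c1c(OCOC)c(Br)c(C)cc1OCOC | intermediate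
31 | rac-[3-bromo-2,6-bis(methoxymethoxy)-4-methylphenyl][2-(hydroxymethyl)-3,5-bis(methoxymethoxy)-6-(3-methylbut-2-en-1-yl)phenyl]methanol | CC(C)=CCc1c(OCOC)cc(OCOC)c(CO)c1C(O)c1c(OCOC)c(Br)c(C)cc1OCOC | intermediate
32 | bis(dimethylalkoxysulfonium) dichloride of 31 (not isolated) | CC(C)=CCc1c(OCOC)cc(OCOC)c(CO[S+](C)C)c1C(O[S+](C)C)c1c(OCOC)c(Br)c(C)cc1OCOC.[Cl-].[Cl-] | intermediate
33 | 2-[3-bromo-2,6-bis(methoxymethoxy)-4-methylbenzoyl]-4,6-bis(methoxymethoxy)-3-(3-methylbut-2-en-1-yl)benzaldehyde | CC(C)=CCc1c(OCOC)cc(OCOC)c(C=O)c1C(=O)c1c(OCOC)c(Br)c(C)cc1OCOC | intermediate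
34 | Pestalone C | CC(C)=CCc1c(O)cc(O)c(C=O)c1C(=O)c1c(O)cc(C)c(Br)c1O | target

## Step count and risks

Total step count: 18. Longest linear sequence: 16 (steps 1–9, then 12–18).

Steps most likely to fail:

**Step 12 (benzannulation).** The ketene–alkyne cycloaddition may be slowed by the crowded propargylic position. Vinylketene dimerisation, acylation of the new phenol by vinylketene, or thermal silyl shift of the siloxyalkyne could then take over.
Fallback, from lactol 9 to diol 31: ring B would be attached ready-made by carbonyl addition. Orcinol F1 is converted (MOMCl, NaH, DMF) to 1,3-bis(methoxymethoxy)-5-methylbenzene F2. Lithiation between the two acetal oxygens and iodination (n-BuLi, THF, 0 °C; I2) gives 2-iodo-1,3-bis(methoxymethoxy)-5-methylbenzene F3. Bromination (NBS, MeCN) gives 1-bromo-3-iodo-2,4-bis(methoxymethoxy)-6-methylbenzene F4. Selective iodine–magnesium exchange (i-PrMgCl·LiCl, THF, −30 °C) gives [3-bromo-2,6-bis(methoxymethoxy)-4-methylphenyl]magnesium chloride F5. Addition of F5 (3 equiv) to lactol 9 (THF, −30 °C → rt) should give diol 31 directly, and the route continues with step 17.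

**Step 5 (Stille prenylation).** Allylic transposition during transmetalation or reductive elimination may deliver the branched 1,1-dimethylallyl isomer. Slow coupling at the doubly ortho-substituted bromide may also lead to protodebromination.
Fallback, from bromide 6 to prenylphthalide 8: Stille coupling with allyltributylstannane (Pd(PPh3)4, DMF, 90 °C), which has no regiochemical ambiguity, gives 7-allyl-4,6-bis(methoxymethoxy)isobenzofuran-1(3H)-one F6. Olefin cross-metathesis of F6 with 2-methylbut-2-ene (second-generation Grubbs catalyst, CH2Cl2, 40 °C) should then give 8.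

**Step 17 (double Swern oxidation).** The benzhydryl alkoxysulfonium ion may ionise to a ring B stabilised cation, followed by chloride capture or cyclisation onto the neighbouring oxygen. Alternatively one hydroxyl may be oxidised ahead of the other, with lactol formation and over-oxidation to a lactone.
Fallback, from diol 31 to keto aldehyde 33: the ketone is made first. Selective acetylation of the unhindered primary hydroxyl (Ac2O, pyridine, CH2Cl2, 0 °C) gives the rac-monoacetate F7. Oxidation of the carbinol (Dess–Martin periodinane, NaHCO3, CH2Cl2) gives the keto acetate F8. Methanolysis (K2CO3, MeOH, 0 °C) gives the hydroxy ketone F9, which equilibrates with a cyclic hemiketal that has no carbinol hydrogen and so cannot go on to a lactone. A second Dess–Martin oxidation of F9 should give 33.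

## Further compounds

F1 | step 12 | orcinol (5-methylbenzene-1,3-diol) | Cc1cc(O)cc(O)c1
F2 | step 12 | 1,3-bis(methoxymethoxy)-5-methylbenzene | COCOc1cc(C)cc(OCOC)c1
F3 | step 12 | 2-iodo-1,3-bis(methoxymethoxy)-5-methylbenzene | COCOc1cc(C)cc(OCOC)c1I
F4 | step 12 | 1-bromo-3-iodo-2,4-bis(methoxymethoxy)-6-methylbenzene | COCOc1cc(C)c(Br)c(OCOC)c1I
F5 | step 12 | [3-bromo-2,6-bis(methoxymethoxy)-4-methylphenyl]magnesium chloride | COCOc1cc(C)c(Br)c(OCOC)c1[Mg]Cl
F6 | step 5 | 7-allyl-4,6-bis(methoxymethoxy)isobenzofuran-1(3H)-one | C=CCc1c(OCOC)cc(OCOC)c2c1C(=O)OC2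
F7 | step 17 | rac-2-[(3-bromo-2,6-bis(methoxymethoxy)-4-methylphenyl)(hydroxy)methyl]-4,6-bis(methoxymethoxy)-3-(3-methylbut-2-en-1-yl)benzyl acetate | CC(C)=CCc1c(OCOC)cc(OCOC)c(COC(C)=O)c1C(O)c1c(OCOC)c(Br)c(C)cc1OCOC
F8 | step 17 | 2-[3-bromo-2,6-bis(methoxymethoxy)-4-methylbenzoyl]-4,6-bis(methoxymethoxy)-3-(3-methylbut-2-en-1-yl)benzyl acetate | CC(C)=CCc1c(OCOC)cc(OCOC)c(COC(C)=O)c1C(=O)c1c(OCOC)c(Br)c(C)cc1OCOC
F9 | step 17 | [3-bromo-2,6-bis(methoxymethoxy)-4-methylphenyl][2-(hydroxymethyl)-3,5-bis(methoxymethoxy)-6-(3-methylbut-2-en-1-yl)phenyl]methanone | CC(C)=CCc1c(OCOC)cc(OCOC)c(CO)c1C(=O)c1c(OCOC)c(Br)c(C)cc1OCOC
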